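**Retrosynthetic overview**
1. The strategy rests on ring A, the benzene ring that bears the prenyl group. Going round it: C1 is bonded to Cb (the oxepine alkene carbon that has no pyran oxygen), C2 is CH, C3 bears prenyl, C4 bears OH, C5 is CH, C6 bears the oxepine oxygen. It is a resorcinol with a carbon substituent para to each oxygen, and it is assembled from open-chain carbons, not by substitution of a resorcinol.
2. Late disconnections: the three silyl ethers, then the oxepine C–O bond between the ring A oxygen and the ring B C–Br carbon (intramolecular Ullmann etherification of phenol 30).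
3. Ring A: α-diazo dienone 22 plus (triisopropylsilyloxy)acetylene 26, by photochemical Wolff rearrangement, ketene–alkyne [2+2] addition, four-electron ring opening and six-electron ring closure.
4. 22 comes from aldehyde 16 (aldol condensation with 6-methylhept-5-en-2-one, diazo transfer). 16 comes from dihydropyran 15 (formylation at Cb). 15 comes from hydroxy ketone 14, made from Weinreb amide 9 and the ring B Grignard reagent 13 (from 3-bromophenol).
5. 9 comes from nerol: asymmetric epoxidation sets both stereocentres, then two-carbon extension and 5-exo lactonisation with inversion at the secondary carbon. Ring order: dihydropyran (step 10), ring A (step 15), oxepine (step 16); ring B is carried in intact.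

Key step: step 15

Abbreviations: TBS = tert-butyl(dimethyl)silyl; TIPS = tri(propan-2-yl)silyl; Ar = 2-bromo-4-(TIPS-oxy)phenyl; P = (5S,6S)-2-Ar-5-(TBS-oxy)-6-methyl-6-(4-methylpent-3-en-1-yl)-5,6-dihydro-4H-pyran-3-yl, bonded through Cb.
Remark: the target is 2S,3S in dihydropyran numbering (O1, quaternary C2, carbinol C3). Compound 14 is written as the open hydroxy ketone; it may equilibrate with its cyclic hemiketal, and both forms lead to 15.

**Step 1**
Reactants: 1 nerol
Product: 2 [(2R,3S)-3-methyl-3-(4-methylpent-3-en-1-yl)oxiran-2-yl]methanol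
Conditions: Ti(Oi-Pr)4 (cat.), D-(−)-diisopropyl tartrate (cat.), t-BuOOH, 4 Å MS, CH2Cl2, −20 °C
Reagents that add atoms: tert-butyl hydroperoxide, CC(C)(C)OO
Why: Katsuki–Sharpless asymmetric epoxidation; the titanium tartrate complex delivers oxygen to one face of the allylic alkene (reagent control, the D-(−)-tartrate giving 2R,3S), the Z geometry passes stereospecifically into the cis-epoxide so both stereocentres are set together, and the remote trisubstituted alkene has no directing hydroxyl.

**Step 2**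
Reactants: 2 [(2R,3S)-3-methyl-3-(4-methylpent-3-en-1-yl)oxiran-2-yl]methanol
Product: 4 methyl (2E)-3-[(2R,3S)-3-methyl-3-(4-methylpent-3-en-1-yl)oxiran-2-yl]prop-2-enoate, via epoxy aldehyde 3 (not isolated)
Conditions: PhI(OAc)2, TEMPO (cat.), CH2Cl2, rt; then Ph3P=CHCO2Me (excess), rt
Reagents that add atoms: methyl (triphenylphosphoranylidene)acetate, COC(=O)C=P(c1ccccc1)(c1ccccc1)c1ccccc1
Why: nitroxyl-catalysed oxidation stops at the aldehyde without touching epoxide or alkene, and Wittig olefination with the stabilised ylide in the same flask should give the E-enoate while the sensitive epoxy aldehyde is never isolated.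

**Step 3**
Reactants: 4 methyl (2E)-3-[(2R,3S)-3-methyl-3-(4-methylpent-3-en-1-yl)oxiran-2-yl]prop-2-enoate
Product: 5 methyl 3-[(2R,3S)-3-methyl-3-(4-methylpent-3-en-1-yl)oxiran-2-yl]propanoate
Conditions: 2-nitrobenzenesulfonylhydrazide, Et3N, CH2Cl2, rt
Reagents that add atoms: none
Why: diimide reduction; concerted syn transfer of H2 to the unhindered 1,2-disubstituted conjugated C=C is much faster than to the trisubstituted alkene, and the allylic epoxide is not opened as it could be under metal-catalysed hydrogenation.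

**Step 4**
Reactants: 5 methyl 3-[(2R,3S)-3-methyl-3-(4-methylpent-3-en-1-yl)oxiran-2-yl]propanoate
Product: 7 (5S)-5-[(2S)-2-hydroxy-6-methylhept-5-en-2-yl]oxolan-2-one, via epoxy acid 6 (not isolated)
Conditions: LiOH, THF–H2O, rt; then 1 M HCl to pH 4, rt
Reagents that add atoms: lithium hydroxide (one carboxyl oxygen), [Li+].[OH-]
Why: saponification followed by intramolecular epoxide opening; the carboxyl oxygen attacks the less substituted epoxide carbon in the 5-exo mode by SN2 with inversion (R becomes S) while the tertiary C–O bond is untouched (S kept), and this kinetically preferred γ-lactonisation is used because opening at the tertiary carbon in the 6-endo mode is not dependable.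

**Step 5**
Reactants: 7 (5S)-5-[(2S)-2-hydroxy-6-methylhept-5-en-2-yl]oxolan-2-one
Product: 8 (4S,5S)-4,5-dihydroxy-N-methoxy-N,5,9-trimethyldec-8-enamide
Conditions: MeNHOMe·HCl, i-PrMgCl, THF, −20 → 0 °C
Reagents that add atoms: N,O-dimethylhydroxylamine hydrochloride, CNOC.Cl
Why: Weinreb aminolysis of the lactone by the chloromagnesium amide opens the ring, which frees the secondary hydroxyl for protection and provides an acyl group that takes up only one equivalent of an organometallic reagent.

**Step 6**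
Reactants: 8 (4S,5S)-4,5-dihydroxy-N-methoxy-N,5,9-trimethyldec-8-enamide
Product: 9 (4S,5S)-4-(TBS-oxy)-5-hydroxy-N-methoxy-N,5,9-trimethyldec-8-enamide
Conditions: TBSOTf, 2,6-lutidine, CH2Cl2, −78 °C
Reagents that add atoms: tert-butyl(dimethyl)silyl trifluoromethanesulfonate, CC(C)(C)[Si](C)(C)OS(=O)(=O)C(F)(F)F
Why: at low temperature the silyl triflate silylates the secondary hydroxyl far faster than the neighbouring tertiary one, which must stay free to become the pyran oxygen, and prompt silylation prevents relactonisation of the γ-hydroxy amide.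

**Step 7**
Reactants: 10 3-bromophenol
Product: 11 3-bromo-4-iodophenol
Conditions: N-iodosuccinimide, TsOH (cat.), MeCN, 0 °C → rt
Reagents that add atoms: N-iodosuccinimide, O=C1CCC(=O)N1I
Why: electrophilic aromatic iodination para to the hydroxyl should dominate, and it gives two different halogens that can be used one after the other.

**Step 8**
Reactants: 11 3-bromo-4-iodophenol
Product: 12 (3-bromo-4-iodophenoxy)tri(propan-2-yl)silane
Conditions: TIPSCl, imidazole, DMF, rt
Reagents that add atoms: chlorotri(propan-2-yl)silane, CC(C)[Si](Cl)(C(C)C)C(C)C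
Why: standard silylation of a phenol; the bulky TIPS ether should survive Grignard reagents, mild acid, amide bases and carbonate, and is removed by fluoride at the end.

**Step 9**
Reactants: 12 (3-bromo-4-iodophenoxy)tri(propan-2-yl)silane; 9 (4S,5S)-4-(TBS-oxy)-5-hydroxy-N-methoxy-N,5,9-trimethyldec-8-enamide
Product: 14 (4S,5S)-1-Ar-4-(TBS-oxy)-5-hydroxy-5,9-dimethyldec-8-en-1-one, via aryl Grignard reagent 13 (not isolated)
Conditions: 12, i-PrMgCl·LiCl, THF, −20 °C; then 9 (after t-BuMgCl, 1 equiv), −20 → 0 °C; aq. NH4Cl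
Reagents that add atoms: none
Why: iodine–magnesium exchange is much faster at C–I than at C–Br and the ortho-bromoaryl Grignard reagent is stable below ambient temperature; its addition to the Weinreb amide stops at the chelated tetrahedral adduct so work-up gives the ketone, and the tertiary hydroxyl is masked as its magnesium alkoxide by the non-nucleophilic t-BuMgCl.

**Step 10**
Reactants: 14 (4S,5S)-1-Ar-4-(TBS-oxy)-5-hydroxy-5,9-dimethyldec-8-en-1-one
Product: 15 (2S,3S)-6-Ar-3-(TBS-oxy)-2-methyl-2-(4-methylpent-3-en-1-yl)-3,4-dihydro-2H-pyran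
Conditions: PPTS (cat.), toluene, 4 Å MS, 80 °C
Reagents that add atoms: none
Why: acid-catalysed cyclodehydration; the tertiary hydroxyl adds to the ketone carbonyl (6-exo-trig) and the resulting oxocarbenium ion loses a proton from the only neighbouring CH2 to give the aryl-substituted endocyclic enol ether, and the weak pyridinium acid should spare the silyl ethers and the trisubstituted alkene.

**Step 11**
Reactants: 15 (2S,3S)-6-Ar-3-(TBS-oxy)-2-methyl-2-(4-methylpent-3-en-1-yl)-3,4-dihydro-2H-pyran
Product: 16 (5S,6S)-2-Ar-5-(TBS-oxy)-6-methyl-6-(4-methylpent-3-en-1-yl)-5,6-dihydro-4H-pyran-3-carbaldehyde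
Conditions: POCl3, DMF, 0 °C → rt; then aq. NaOAc
Reagents that add atoms: N,N-dimethylformamide (formyl carbon), CN(C)C=O; water (formyl oxygen), O
Why: Vilsmeier–Haack formylation; the enol ether attacks the chloroiminium ion with its β-carbon (the future Cb), proton loss restores the enol ether and hydrolysis gives the β-alkoxy enal, as in the formylation of glycals.

**Step 12**
Reactants: 16 (5S,6S)-2-Ar-5-(TBS-oxy)-6-methyl-6-(4-methylpent-3-en-1-yl)-5,6-dihydro-4H-pyran-3-carbaldehyde; 17 6-methylhept-5-en-2-one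
Product: 20 (1E)-7-methyl-1-P-octa-1,6-dien-3-one, via lithium enolate 18 (not isolated), via aldol adduct 19 (not isolated)
Conditions: 17, LiN(i-Pr)2, THF, −78 °C; then 16; then MsCl, −78 → 0 °C; DBU, rt
Reagents that add atoms: none
Why: directed aldol condensation; kinetic deprotonation of the methyl ketone occurs at the methyl group, the enolate adds to the non-enolisable aldehyde, and mesylation with E1cB elimination should give the E-dienone, which puts four of the six future ring A carbons in a row.

**Step 13**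
Reactants: 20 (1E)-7-methyl-1-P-octa-1,6-dien-3-one
Product: 22 (1E)-4-diazo-7-methyl-1-P-octa-1,6-dien-3-one, via trifluoroacetyl diketone 21 (not isolated)
Conditions: LiN(SiMe3)2, THF, −78 °C; CF3CO2CH2CF3; aq. NH4Cl; then MsN3, Et3N, H2O, MeCN, rt
Reagents that add atoms: methanesulfonyl azide, CS(=O)(=O)N=[N+]=[N-]
Why: detrifluoroacetylative (Regitz-type) diazo transfer; kinetic enolisation at the saturated α'-carbon, C-trifluoroacetylation to activate that position, then transfer of N2 from the sulfonyl azide with loss of the trifluoroacetyl group, a sequence developed for α'-diazo enones where direct transfer to a simple ketone fails.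

**Step 14**
Reactants: 23 acetylene
Product: 26 (ethynyloxy)tri(propan-2-yl)silane [(triisopropylsilyloxy)acetylene], via lithium acetylide 24 (not isolated), via lithium ethynolate 25 (not isolated)
Conditions: n-BuLi, THF, −78 °C (excess acetylene); t-BuOOLi (from t-BuOOH and LiN(SiMe3)2), −78 → −20 °C; TIPSOTf, −78 → 0 °C
Reagents that add atoms: tert-butyl hydroperoxide (oxygen), CC(C)(C)OO; tri(propan-2-yl)silyl trifluoromethanesulfonate, CC(C)[Si](OS(=O)(=O)C(F)(F)F)(C(C)C)C(C)C
Why: oxidation of a lithium acetylide by lithium tert-butyl peroxide gives the lithium ynolate, which the bulky silyl triflate should silylate on oxygen; this is the usual route from terminal alkynes to 1-silyloxyalkynes, applied here to acetylene itself with the monolithium acetylide kept cold in excess acetylene to suppress disproportionation.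

**Step 15**
Reactants: 22 (1E)-4-diazo-7-methyl-1-P-octa-1,6-dien-3-one; 26 (ethynyloxy)tri(propan-2-yl)silane
Product: 30 4-(3-methylbut-2-en-1-yl)-2-P-5-(TIPS-oxy)phenol, via vinylketene 27 (not isolated), via cyclobutenone 28 (not isolated), via dienylketene 29 (not isolated)
Conditions: hν (365 nm), 26 (3 equiv), degassed ClCH2CH2Cl, rt; then 80 °C
Reagents that add atoms: none
Why: Excitation of the diazo ketone expels N2 and the alkenyl group shifts from the carbonyl carbon to the former diazo carbon (Wolff rearrangement), giving vinylketene 27 with prenyl on its α-carbon; the electron-rich ynol ether then adds across the ketene C=C in a [2+2] cycloaddition, its nucleophilic CH carbon bonding to the ketene carbonyl carbon, to give 4-alkenylcyclobutenone 28. Four-electron electrocyclic opening of 28 on warming gives dienylketene 29, and ring A is closed by six-electron electrocyclic closure between the ketene carbon and the alkene carbon that carries the pyranyl group, followed by tautomerisation to the phenol. This is the Danheiser benzannulation in its photochemical Wolff version, and the closest precedent is that reaction with trialkylsilyloxyalkynes as ketene partners. No stereocentre is created (the quaternary carbon of 28 is transient) and the two existing centres are remote from the reacting atoms. The step needs the regiochemistry of the [2+2] addition, which the polarisation of the O-silyl alkyne secures (OSi ends up meta to the new OH and ortho to prenyl, and the new OH is the only free hydroxyl), and it needs chemoselectivity over the two isolated trisubstituted alkenes, which are much poorer ketene partners than an ynol ether. The E geometry of the enone C=C keeps the ketene carbon away from the enol ether C=C so the vinylketene cannot close on itself, and long-wavelength light should spare the aryl bromide.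

**Step 16**
Reactants: 30 4-(3-methylbut-2-en-1-yl)-2-P-5-(TIPS-oxy)phenol
Product: 31 target with the secondary hydroxyl as TBS ether and both phenols as TIPS ethers
Conditions: CuI (20–50 mol %), N,N-dimethylglycine hydrochloride, Cs2CO3, 1,4-dioxane, 100 °C
Reagents that add atoms: none
Why: intramolecular Ullmann diaryl ether synthesis; the two aryl groups are held cis on the ring C=C, so the only free hydroxyl sits next to the aryl bromide and the copper phenoxide closes the seven-membered oxepine, and the amino acid ligand lets the coupling run at a temperature the silyl ethers should tolerate.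

**Step 17**
Reactants: 31 target with the secondary hydroxyl as TBS ether and both phenols as TIPS ethers
Product: 32 CNP0185870.1
Conditions: Bu4NF, AcOH, THF, 0 → 40 °C
Reagents that add atoms: none
Why: fluoride cleaves the two aryl TIPS ethers and the secondary TBS ether, and buffering with acetic acid keeps the electron-rich polyphenol from standing as a free phenoxide; no stereocentre is touched.

**Compound list**
1 | nerol, (2Z)-3,7-dimethylocta-2,6-dien-1-ol | CC(C)=CCC/C(C)=C\CO | starting material
2 | [(2R,3S)-3-methyl-3-(4-methylpent-3-en-1-yl)oxiran-2-yl]methanol | CC(C)=CCC[C@]1(C)O[C@@H]1CO | intermediate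
3 | (2S,3S)-3-methyl-3-(4-methylpent-3-en-1-yl)oxirane-2-carbaldehyde | CC(C)=CCC[C@]1(C)O[C@@H]1C=O | intermediate (not isolated)
4 | methyl (2E)-3-[(2R,3S)-3-methyl-3-(4-methylpent-3-en-1-yl)oxiran-2-yl]prop-2-enoate | CC(C)=CCC[C@]1(C)O[C@@H]1/C=C/C(=O)OC | intermediate
5 | methyl 3-[(2R,3S)-3-methyl-3-(4-methylpent-3-en-1-yl)oxiran-2-yl]propanoate | CC(C)=CCC[C@]1(C)O[C@@H]1CCC(=O)OC | intermediate
6 | 3-[(2R,3S)-3-methyl-3-(4-methylpent-3-en-1-yl)oxiran-2-yl]propanoic acid (formed as its lithium salt) | CC(C)=CCC[C@]1(C)O[C@@H]1CCC(=O)O | intermediate (not isolated)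
7 | (5S)-5-[(2S)-2-hydroxy-6-methylhept-5-en-2-yl]oxolan-2-one | CC(C)=CCC[C@](C)(O)[C@@H]1CCC(=O)O1 | intermediate
8 | (4S,5S)-4,5-dihydroxy-N-methoxy-N,5,9-trimethyldec-8-enamide | CC(C)=CCC[C@](C)(O)[C@@H](O)CCC(=O)N(C)OC | intermediate
9 | (4S,5S)-4-(TBS-oxy)-5-hydroxy-N-methoxy-N,5,9-trimethyldec-8-enamide | CC(C)=CCC[C@](C)(O)[C@@H](O[Si](C)(C)C(C)(C)C)CCC(=O)N(C)OC | intermediate
10 | 3-bromophenol | Oc1cccc(Br)c1 | starting material
11 | 3-bromo-4-iodophenol | Oc1ccc(I)c(Br)c1 | intermediate
12 | (3-bromo-4-iodophenoxy)tri(propan-2-yl)silane | CC(C)[Si](Oc1ccc(I)c(Br)c1)(C(C)C)C(C)C | intermediate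
13 | [2-bromo-4-(TIPS-oxy)phenyl]magnesium chloride | CC(C)[Si](Oc1ccc([Mg]Cl)c(Br)c1)(C(C)C)C(C)C | intermediate (not isolated)
14 | (4S,5S)-1-Ar-4-(TBS-oxy)-5-hydroxy-5,9-dimethyldec-8-en-1-one | CC(C)=CCC[C@](C)(O)[C@@H](O[Si](C)(C)C(C)(C)C)CCC(=O)c1ccc(O[Si](C(C)C)(C(C)C)C(C)C)cc1Br | intermediate
15 | (2S,3S)-6-Ar-3-(TBS-oxy)-2-methyl-2-(4-methylpent-3-en-1-yl)-3,4-dihydro-2H-pyran | CC(C)=CCC[C@]1(C)OC(c2ccc(O[Si](C(C)C)(C(C)C)C(C)C)cc2Br)=CC[C@@H]1O[Si](C)(C)C(C)(C)C | intermediate
16 | (5S,6S)-2-Ar-5-(TBS-oxy)-6-methyl-6-(4-methylpent-3-en-1-yl)-5,6-dihydro-4H-pyran-3-carbaldehyde | CC(C)=CCC[C@]1(C)OC(c2ccc(O[Si](C(C)C)(C(C)C)C(C)C)cc2Br)=C(C=O)C[C@@H]1O[Si](C)(C)C(C)(C)C | intermediate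
17 | 6-methylhept-5-en-2-one | CC(=O)CCC=C(C)C | starting material
18 | lithium 6-methylhepta-1,5-dien-2-olate | C=C(O[Li])CCC=C(C)C | intermediate (not isolated)
19 | 1-hydroxy-7-methyl-1-P-oct-6-en-3-one (both epimers at the new carbinol carbon) | CC(C)=CCC[C@]1(C)OC(c2ccc(O[Si](C(C)C)(C(C)C)C(C)C)cc2Br)=C(C(O)CC(=O)CCC=C(C)C)C[C@@H]1O[Si](C)(C)C(C)(C)C | intermediate (not isolated)
20 | (1E)-7-methyl-1-P-octa-1,6-dien-3-one | CC(C)=CCC[C@]1(C)OC(c2ccc(O[Si](C(C)C)(C(C)C)C(C)C)cc2Br)=C(/C=C/C(=O)CCC=C(C)C)C[C@@H]1O[Si](C)(C)C(C)(C)C | intermediate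
21 | (1E)-7-methyl-1-P-4-(trifluoroacetyl)octa-1,6-dien-3-one | CC(C)=CCC[C@]1(C)OC(c2ccc(O[Si](C(C)C)(C(C)C)C(C)C)cc2Br)=C(/C=C/C(=O)C(CC=C(C)C)C(=O)C(F)(F)F)C[C@@H]1O[Si](C)(C)C(C)(C)C | intermediate (not isolated)
22 | (1E)-4-diazo-7-methyl-1-P-octa-1,6-dien-3-one | CC(C)=CCC[C@]1(C)OC(c2ccc(O[Si](C(C)C)(C(C)C)C(C)C)cc2Br)=C(C[C@@H]1O[Si](C)(C)C(C)(C)C)/C=C/C(=O)C(=[N+]=[N-])CC=C(C)C | intermediate
23 | acetylene | C#C | starting material
24 | lithium acetylide | [Li]C#C | intermediate (not isolated)
25 | lithium ethynolate | [Li]OC#C | intermediate (not isolated)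
26 | (ethynyloxy)tri(propan-2-yl)silane | C#CO[Si](C(C)C)(C(C)C)C(C)C | intermediate
27 | (3E)-2-(3-methylbut-2-en-1-yl)-4-P-buta-1,3-dien-1-one | CC(C)=CCC[C@]1(C)OC(c2ccc(O[Si](C(C)C)(C(C)C)C(C)C)cc2Br)=C(C[C@@H]1O[Si](C)(C)C(C)(C)C)/C=C/C(CC=C(C)C)=C=O | intermediate (not isolated)
28 | 4-(3-methylbut-2-en-1-yl)-4-[(E)-2-P-ethenyl]-3-(TIPS-oxy)cyclobut-2-en-1-one (either configuration at C4) | CC(C)=CCC[C@]1(C)OC(c2ccc(O[Si](C(C)C)(C(C)C)C(C)C)cc2Br)=C(C[C@@H]1O[Si](C)(C)C(C)(C)C)/C=C/C1(CC=C(C)C)C(=O)C=C1O[Si](C(C)C)(C(C)C)C(C)C | intermediate (not isolated)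
29 | (5E)-4-(3-methylbut-2-en-1-yl)-6-P-3-(TIPS-oxy)hexa-1,3,5-trien-1-one | CC(C)=CCC[C@]1(C)OC(c2ccc(O[Si](C(C)C)(C(C)C)C(C)C)cc2Br)=C(C[C@@H]1O[Si](C)(C)C(C)(C)C)/C=C/C(CC=C(C)C)=C(O[Si](C(C)C)(C(C)C)C(C)C)C=C=O | intermediate (not isolated)
30 | 4-(3-methylbut-2-en-1-yl)-2-P-5-(TIPS-oxy)phenol | CC(C)=CCC[C@]1(C)OC(c2ccc(O[Si](C(C)C)(C(C)C)C(C)C)cc2Br)=C(C[C@@H]1O[Si](C)(C)C(C)(C)C)c1cc(CC=C(C)C)c(O[Si](C(C)C)(C(C)C)C(C)C)cc1O | intermediate
31 | target with the secondary hydroxyl as TBS ether and both phenols as TIPS ethers | CC(C)=CCC[C@]1(C)OC2=C(C[C@@H]1O[Si](C)(C)C(C)(C)C)c1cc(CC=C(C)C)c(O[Si](C(C)C)(C(C)C)C(C)C)cc1Oc1cc(O[Si](C(C)C)(C(C)C)C(C)C)ccc12 | intermediate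
32 | CNP0185870.1 | CC(C)=CCC[C@]1(C)OC2=C(C[C@@H]1O)c1cc(CC=C(C)C)c(O)cc1Oc1cc(O)ccc12 | target

**Step count**
Total: 17 steps. Longest linear sequence: 14 steps (1–6, 9–13, 15–17, from nerol).

**Steps most likely to fail**

Step 15. The light may isomerise the E-enone before nitrogen is lost, after which the ketene or the dienone can close onto the enol ether C=C. The keto carbene may also undergo a 1,2-hydrogen shift from the prenyl CH2 instead of the Wolff shift, and the ketene may be consumed by dimerisation or by acylating the product phenol.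
Fallback (ring A brought in preformed; sets out from 15, returns at 32):
- 15 is iodinated at Cb (N-iodosuccinimide, 2,6-lutidine, MeCN, 0 °C) to the 5-iodo dihydropyran F1.
- Separately, commercial 4,6-dibromoresorcinol is silylated (TIPSCl, imidazole, DMF) to the bis(TIPS) ether F2.
- One bromine of F2 is exchanged (n-BuLi, THF, −78 °C) and the aryllithium is prenylated (prenyl bromide, CuBr·SMe2 cat.) to the bromo prenyl arene F3.
- A second exchange on F3, trapped with i-PrOBpin, gives the pinacol boronate F4.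
- Suzuki–Miyaura coupling of F1 with F4 (PdCl2(dppf), aq. K3PO4, THF, 50 °C), in which the vinyl C–I bond should react before the aryl C–Br bond, gives the fully silylated bromo diaryl enol ether F5.
- Bu4NF removes all four silyl groups to give the bromo tetrol F6.
- Ullmann closure under the conditions of step 16 at high dilution, where only the hydroxyl ortho to Cb can reach the bromide, gives 32.

Step 14. The monolithium acetylide may disproportionate before it is oxidised, the unhindered parent ynolate may be silylated on carbon (giving a silylketene) instead of on oxygen, and the volatile, moisture-sensitive ynol ether may be lost on isolation.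
Fallback (an alkyl ynol ether with a fluoride-labile O-substituent; sets out from 22, returns at 32):
- 2-(Trimethylsilyl)ethanol is added to trichloroethylene (KH, THF) to give the dichlorovinyl ether F7.
- n-BuLi (2.5 equiv, −78 → −40 °C, MeOH quench) converts F7 into the 2-(trimethylsilyl)ethyl ynol ether F8.
- 22 and F8 under the conditions of step 15 give the ring A phenol F9, which carries a 2-(trimethylsilyl)ethyl ether in place of the TIPS ether.
- The conditions of step 16 close the oxepine F10.
- Bu4NF (THF, 60 °C) removes TBS, TIPS and the 2-(trimethylsilyl)ethyl group (as ethene and fluorotrimethylsilane) to give 32.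

Step 16. Oxidative addition to the hindered, electron-rich aryl bromide may be slow, so that protodebromination, or carbonate-induced loss of the aryl silyl ethers followed by intermolecular etherification, takes over.
Fallback (polarity of ring B reversed; sets out from 30, returns at 31):
- Miyaura borylation of the aryl bromide (PdCl2(dppf), B2pin2, KOAc, 1,4-dioxane, 90 °C) gives the aryl pinacol boronate F11.
- Intramolecular Chan–Lam etherification with the ring A phenol (Cu(OAc)2, pyridine, B(OH)3, 4 Å MS, MeCN, air, 60 °C) gives 31.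

**Further compounds**
F1 | step 15 | (2S,3S)-6-Ar-3-(TBS-oxy)-5-iodo-2-methyl-2-(4-methylpent-3-en-1-yl)-3,4-dihydro-2H-pyran | CC(C)=CCC[C@]1(C)OC(c2ccc(O[Si](C(C)C)(C(C)C)C(C)C)cc2Br)=C(I)C[C@@H]1O[Si](C)(C)C(C)(C)C
F2 | step 15 | 1,5-dibromo-2,4-bis(TIPS-oxy)benzene | CC(C)[Si](Oc1cc(O[Si](C(C)C)(C(C)C)C(C)C)c(Br)cc1Br)(C(C)C)C(C)C
F3 | step 15 | 1-bromo-5-(3-methylbut-2-en-1-yl)-2,4-bis(TIPS-oxy)benzene | CC(C)=CCc1cc(Br)c(O[Si](C(C)C)(C(C)C)C(C)C)cc1O[Si](C(C)C)(C(C)C)C(C)C
F4 | step 15 | 2-[5-(3-methylbut-2-en-1-yl)-2,4-bis(TIPS-oxy)phenyl]-4,4,5,5-tetramethyl-1,3,2-dioxaborolane | CC(C)=CCc1cc(B2OC(C)(C)C(C)(C)O2)c(O[Si](C(C)C)(C(C)C)C(C)C)cc1O[Si](C(C)C)(C(C)C)C(C)C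
F5 | step 15 | 1-P-5-(3-methylbut-2-en-1-yl)-2,4-bis(TIPS-oxy)benzene | CC(C)=CCC[C@]1(C)OC(c2ccc(O[Si](C(C)C)(C(C)C)C(C)C)cc2Br)=C(C[C@@H]1O[Si](C)(C)C(C)(C)C)c1cc(CC=C(C)C)c(O[Si](C(C)C)(C(C)C)C(C)C)cc1O[Si](C(C)C)(C(C)C)C(C)C
F6 | step 15 | 4-[(2S,3S)-6-(2-bromo-4-hydroxyphenyl)-3-hydroxy-2-methyl-2-(4-methylpent-3-en-1-yl)-3,4-dihydro-2H-pyran-5-yl]-6-(3-methylbut-2-en-1-yl)benzene-1,3-diol | CC(C)=CCC[C@]1(C)OC(c2ccc(O)cc2Br)=C(C[C@@H]1O)c1cc(CC=C(C)C)c(O)cc1O
F7 | step 14 | [2-(1,2-dichloroethenyloxy)ethyl]trimethylsilane | C[Si](C)(C)CCOC(Cl)=CCl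
F8 | step 14 | [2-(ethynyloxy)ethyl]trimethylsilane | C#COCC[Si](C)(C)C
F9 | step 14 | 4-(3-methylbut-2-en-1-yl)-2-P-5-[2-(trimethylsilyl)ethoxy]phenol | CC(C)=CCC[C@]1(C)OC(c2ccc(O[Si](C(C)C)(C(C)C)C(C)C)cc2Br)=C(C[C@@H]1O[Si](C)(C)C(C)(C)C)c1cc(CC=C(C)C)c(OCC[Si](C)(C)C)cc1O
F10 | step 14 | target with the secondary hydroxyl as TBS ether, the ring B phenol as TIPS ether and the ring A phenol as 2-(trimethylsilyl)ethyl ether | CC(C)=CCC[C@]1(C)OC2=C(C[C@@H]1O[Si](C)(C)C(C)(C)C)c1cc(CC=C(C)C)c(OCC[Si](C)(C)C)cc1Oc1cc(O[Si](C(C)C)(C(C)C)C(C)C)ccc12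
F11 | step 16 | 30 with the bromine replaced by a 4,4,5,5-tetramethyl-1,3,2-dioxaborolan-2-yl group | CC(C)=CCC[C@]1(C)OC(c2ccc(O[Si](C(C)C)(C(C)C)C(C)C)cc2B3OC(C)(C)C(C)(C)O3)=C(C[C@@H]1O[Si](C)(C)C(C)(C)C)c1cc(CC=C(C)C)c(O[Si](C(C)C)(C(C)C)C(C)C)cc1O
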